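No rate constant is given, so the runs have to stand in for the constants, and a ledger of reagent needs none of them.

common to all: substrate 0.10 M

| flask | reagent | remark | time |
|---|---|---|---|
| teal | 0.076 M | run made earlier |  |
| ochre | 0.21 M | run made earlier |  |
| violet | 0.35 M | run made earlier |  |
| north-west | 0.100 M |  | 80 min |
| west | 0.400 M |  | 80 min |

| run | time / min | double product / % | single product / % |
|---|---|---|---|
| teal | 5.00 | 4 | 24 |
| teal | 15.0 | 5 | 32 |
| teal | 25.0 | 9 | 34 |
| teal | 40.0 | 11 | 33 |
| ochre | 5.00 | 18 | 43 |
| ochre | 15.0 | 39 | 49 |
| ochre | 25.0 | 47 | 49 |
| ochre | 40.0 | 53 | 47 |
| violet | 5.00 | 33 | 48 |
| violet | 15.0 | 52 | 47 |
| violet | 25.0 | 54 | 44 |
| violet | 40.0 | 61 | 40 |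

(readings scatter by 1.5 percentage points)

- the analysis behind the earlier runs scatters by 1.5 percentage points, standard deviation

1. which of these holds the largest part of the substrate at the end of north-west (other mono adduct / single product / double product / substrate)
2. which of these holds the largest part of the substrate at the end of west (other mono adduct / single product / double product / substrate)
3. double product at the end of north-west, in percent of the substrate charged

Each substrate converted takes one reagent, and each double product takes a second. In the ochre run the single product reads about 49% late in the run, so the other share, the part of converted substrate that becomes other mono adduct, reads 51.0%. With that split, the last teal reading counts 78.3% of reagent used, in percent of the substrate, against a charge of 76.0%, so the count closes to within 2.3 percentage points. North-west is charged with 0.100 M of reagent on 0.10 M of substrate, so reagent is the limiting reagent, and once it is consumed, substrate left equals double product.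

The first way to double product takes the price paid in teal, 1.17 reagent per substrate converted, and gives north-west 14.5%. The second way counts lifetimes. Taking the loss of substrate and the loss of other mono adduct as first order in the same reagent, a falling reagent slows both clocks alike and the ratio of lifetimes stays constant. Trying a lifetime of other mono adduct 2 times that of substrate, and counting no double product from single product, double product becomes the other share times the square of one minus the root of the substrate left. For the first teal reading this gives 4.16%, and 4% was read. Set equal to the substrate left, it gives north-west 17.4%.

The ways part by 2.9 points, and the first one cheats: double product per substrate converted in teal climbed from 0.0817 to 0.169, so the price is not constant. This reckoning therefore commits to 17.4% double product in north-west, with single product at 40.5%, above other mono adduct at 24.7%. West is charged with more reagent than violet, where double product read 61% against 40% of single product at the last reading, so this reckoning names double product for west.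

The forecast names single product for north-west and double product for west, with 16% double product in north-west: “Single is largest”.

North-west ends with single product largest at 40.3% and 16.6% double product; west ends with double product at 69.6%, above single product at 29.1%. North-west's reagent stands at 0.0588% of its charge, with substrate and double product level at 16.6%, and a reading ten times later leaves double product where it is.

    substrate + reagent → single product (k = 1.39 M⁻¹ min⁻¹)
    substrate + reagent → other mono adduct (k = 1.36 M⁻¹ min⁻¹)
    reagent + single product → double product (k = 0.0272 M⁻¹ min⁻¹)
    reagent + other mono adduct → double product (k = 1.24 M⁻¹ min⁻¹)
    single product → over-reaction product (k = 4.38 × 10⁻⁴ min⁻¹)

The simulated substrate left in north-west, put into the law with the other share, gives 17.9% double product against 16.6%. The neighbouring flask is north-west with 0.060 M of reagent, which is 60.0% of the substrate. Its substrate left, 45.0%, gives by the same law 5.52%, and it holds 5.02%. Its reagent ledger, substrate converted plus double product, closes at 60.0% of the substrate, with 0% of its reagent left. Substrate is the largest holder there, at 45.0% against 26.8% of single product.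

The readings were generated by integration for an exercise.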